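**Retrosynthetic overview**
1. Lespeflorin C5 (17) is unmasked from its bis-TBS ether 16; ring A of 16 is cut across C1'–C2' and C5'–C6' into bis(silyloxy) diene 7 and terminal ynone 14 (Diels–Alder/aromatisation).
2. The strategy rests on ring A, a benzene with five neighbouring substituents: the run C2'(OH)–C3'(CH3)–C4'(OH)–C5'(prenyl) is the carbon/oxygen pattern of a 2-methyl-4-prenylacetoacetate, and C1'(acyl)/C6'(the only ring CH) are the two carbons of a terminal alkynyl ketone.
3. Diene 7 comes from ethyl 2-methylacetoacetate (1) and prenyl bromide (2) by dianion alkylation and twofold O-silylation.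
4. Ynone 14 comes from (S)-3-(4-hydroxyphenyl)lactic acid (8), which supplies ring B and the only stereocentre, by way of Weinreb amide 11 and ethynylmagnesium bromide (12).
5. Ring order: ring B is bought intact; ring A is the only ring made, in step 8.

Key step: step 8

Assumption: (S)-3-(4-hydroxyphenyl)lactic acid is taken as a purchasable single enantiomer; the olefin geometries of the silyl enol ethers 5 and 7 are left uncontrolled because the carbons concerned become aromatic.

**Route**

Step 1
Reactants: 1 ethyl 2-methylacetoacetate; 2 prenyl bromide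
Product: 4 ethyl 2,7-dimethyl-3-oxooct-6-enoate, via sodium lithium dianion 3 (not isolated)
Conditions: NaH (1.1 equiv), THF, 0 °C; n-BuLi (1.05 equiv), 0 °C; 2 (1.1 equiv), 0 °C to rt; cold dilute HCl work-up
Reagents that add atoms: none
Why: Weiler-type beta-keto ester dianion alkylation, in which NaH removes the C2 proton and n-BuLi an acetyl-methyl proton, and the more basic terminal carbanion of 3 should be alkylated by the primary allylic bromide (SN2); the C2 centre of 4 is racemic and irrelevant because it becomes sp2 in step 2.

Step 2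
Reactants: 4 ethyl 2,7-dimethyl-3-oxooct-6-enoate
Product: 5 ethyl 2,7-dimethyl-3-(trimethylsilyloxy)octa-2,6-dienoate
Conditions: TMSCl (1.8 equiv), Et3N (2.0 equiv), toluene, rt, 48–72 h; filtration under argon, concentration
Reagents that add atoms: chlorotrimethylsilane, C[Si](C)(C)Cl
Why: Amine-mediated enolisation and O-silylation of the ketone carbonyl, the first stage of the standard preparation of Chan-type dienes, should give the beta-silyloxy enoate while the ester and the trisubstituted olefin stay untouched.

Step 3
Reactants: 5 ethyl 2,7-dimethyl-3-(trimethylsilyloxy)octa-2,6-dienoate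
Product: 7 1-ethoxy-2,7-dimethyl-1,3-bis(trimethylsilyloxy)octa-1,3,6-triene, via lithium dienolate 6 (not isolated)
Conditions: LiN(i-Pr)2 (LDA, 1.3 equiv), THF, −78 °C, 1 h; TMSCl (1.5 equiv), −78 °C to rt; concentration, hexane, filtration under argon; crude diene used at once
Reagents that add atoms: chlorotrimethylsilane, C[Si](C)(C)Cl
Why: Kinetic gamma-deprotonation of the beta-silyloxy enoate at the C4 methylene gives the extended ester dienolate 6, whose oxygen is silylated by the hard electrophile TMSCl (second stage of the Chan-type diene preparation); the non-aqueous work-up protects the labile silyl ketene acetal.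

Step 4
Reactants: 8 (S)-3-(4-hydroxyphenyl)lactic acid
Product: 9 methyl (2S)-2-hydroxy-3-(4-hydroxyphenyl)propanoate
Conditions: MeOH, H2SO4 (cat.), reflux
Reagents that add atoms: methanol, CO
Why: Fischer esterification in excess methanol touches only the carboxyl group; no bond to the stereocentre is broken and no enolisation occurs under acid, so the S configuration should be kept.

Step 5
Reactants: 9 methyl (2S)-2-hydroxy-3-(4-hydroxyphenyl)propanoate
Product: 10 methyl (2S)-2-(tert-butyldimethylsilyloxy)-3-[4-(tert-butyldimethylsilyloxy)phenyl]propanoate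
Conditions: TBSCl (2.5 equiv), imidazole (5 equiv), DMF, rt
Reagents that add atoms: tert-butyldimethylsilyl chloride, CC(C)(C)[Si](C)(C)Cl
Why: Imidazole-promoted silylation should cap both the phenol and the secondary alcohol as TBS ethers, which tolerate the Grignard reagents, the cycloaddition and brief dilute acid ahead and are removed together by fluoride at the end.

Step 6
Reactants: 10 methyl (2S)-2-(tert-butyldimethylsilyloxy)-3-[4-(tert-butyldimethylsilyloxy)phenyl]propanoate
Product: 11 (2S)-2-(tert-butyldimethylsilyloxy)-3-[4-(tert-butyldimethylsilyloxy)phenyl]-N-methoxy-N-methylpropanamide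
Conditions: MeNHOMe·HCl (1.6 equiv), i-PrMgCl (3.2 equiv), THF, −20 °C to 0 °C; aq. NH4Cl
Reagents that add atoms: N,O-dimethylhydroxylamine hydrochloride, CNOC.Cl
Why: Direct ester-to-Weinreb-amide aminolysis by the chloromagnesium amide generated in the flask, a nucleophilic and only weakly basic reagent that should add to the ester carbonyl faster than it enolises the alpha-silyloxy ester, so the stereocentre is expected to survive.

Step 7
Reactants: 11 (2S)-2-(tert-butyldimethylsilyloxy)-3-[4-(tert-butyldimethylsilyloxy)phenyl]-N-methoxy-N-methylpropanamide; 12 ethynylmagnesium bromide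
Product: 14 (4S)-4-(tert-butyldimethylsilyloxy)-5-[4-(tert-butyldimethylsilyloxy)phenyl]pent-1-yn-3-one, via magnesium hemiaminal chelate 13 (not isolated)
Conditions: 12 (0.5 M in THF, 2.5 equiv), THF, 0 °C to rt; cannulation into vigorously stirred 1 M HCl/Et2O at 0 °C (inverse quench)
Reagents that add atoms: none
Why: Weinreb ketone synthesis, in which the acetylide adds once to give chelate 13 that persists until it meets cold acid, where the released N,O-dimethylhydroxylamine is protonated at once and cannot add to the ynone in conjugate fashion; the weakly basic alkynyl Grignard should not epimerise the alpha-silyloxy centre.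

Step 8
Reactants: 7 1-ethoxy-2,7-dimethyl-1,3-bis(trimethylsilyloxy)octa-1,3,6-triene; 14 (4S)-4-(tert-butyldimethylsilyloxy)-5-[4-(tert-butyldimethylsilyloxy)phenyl]pent-1-yn-3-one
Product: 16 (2S)-2-(tert-butyldimethylsilyloxy)-3-[4-(tert-butyldimethylsilyloxy)phenyl]-1-[2,4-dihydroxy-3-methyl-5-(3-methylbut-2-en-1-yl)phenyl]propan-1-one, via cyclohexa-1,4-diene cycloadduct 15 (not isolated)
Conditions: 7 (1.8 equiv), toluene, 0 °C to 45 °C; then THF, 0.5 M HCl, 0 °C, brief
Reagents that add atoms: none
Why: The electron-rich diene 7 and the electron-poor ynone 14 should unite in a strongly asynchronous normal-demand Diels–Alder reaction (at its stepwise limit a Mukaiyama–Michael addition followed by closure of the allenolate carbon onto the silyloxycarbenium carbon, with the same outcome), the prenyl-bearing CH terminus of 7 bonding to the unsubstituted alkyne carbon (future C5'–C6') and the ketene-acetal carbon to the acyl-bearing alkyne carbon (future C1'–C2'). The closest known reaction type is the benzannulation of Chan- and Brassard-type 1-alkoxy-1,3-bis(silyloxy)dienes with propiolates and alkynyl ketones to 2,4-dihydroxyaryl carbonyl compounds. Ring A is the only ring closed, as a six-membered carbocycle by intermolecular [4+2] union of a four-carbon and a two-carbon unit (6-exo-trig in the stepwise description), giving 15; cold dilute acid then strips the trimethylsilyl groups, the hemiketal expels ethanol, and enolisation of the dienone at the prenyl-bearing carbon delivers the aromatic 2,4-diol, held in the phenol form by the chelating hydrogen bond between the C2' hydroxyl and the aryl ketone. No stereocentre remains in the new ring, so the geometry of 7 and the sp3 ring carbons of 15 are of no consequence, and the S carbinol centre is a spectator that is never deprotonated under these neutral to weakly acidic conditions. The step needs regioselectivity, which polarity matching should secure: both oxygen donor sets of 7 make its CH terminus the most nucleophilic carbon, while the terminal carbon of 14 is at once the most electrophilic and the least hindered alkyne carbon, so the acyl group ends up ortho to the ester-derived oxygen and para to the ketone-derived one.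

Step 9
Reactants: 16 (2S)-2-(tert-butyldimethylsilyloxy)-3-[4-(tert-butyldimethylsilyloxy)phenyl]-1-[2,4-dihydroxy-3-methyl-5-(3-methylbut-2-en-1-yl)phenyl]propan-1-one
Product: 17 Lespeflorin C5
Conditions: TBAF (3.0 equiv), AcOH (3.0 equiv), THF, 0 °C to rt
Reagents that add atoms: none
Why: Fluoride-mediated cleavage of the aryl and the secondary silyl ether, buffered with acetic acid so that neither phenoxide nor enolate accumulates, should suppress alpha-ketol rearrangement, epimerisation of the carbinol centre and cyclisation of the ortho-prenylphenol to a chroman.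

**Compound list**
1 | ethyl 2-methylacetoacetate (ethyl 2-methyl-3-oxobutanoate) | CCOC(=O)C(C)C(C)=O | starting material
2 | prenyl bromide (1-bromo-3-methylbut-2-ene) | CC(C)=CCBr | starting material
3 | sodium lithium dianion of ethyl 2-methylacetoacetate | CCOC([O-])=C(C)C(=C)[O-].[Na+].[Li+] | intermediate
4 | ethyl 2,7-dimethyl-3-oxooct-6-enoate (racemic at C2) | CCOC(=O)C(C)C(=O)CCC=C(C)C | intermediate
5 | ethyl 2,7-dimethyl-3-(trimethylsilyloxy)octa-2,6-dienoate (C2=C3 geometry not controlled) | CCOC(=O)C(C)=C(O[Si](C)(C)C)CCC=C(C)C | intermediate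
6 | lithium dienolate of 5 (deprotonated at C4) | CCOC([O-])=C(C)C(O[Si](C)(C)C)=CCC=C(C)C.[Li+] | intermediate
7 | 1-ethoxy-2,7-dimethyl-1,3-bis(trimethylsilyloxy)octa-1,3,6-triene (diene geometry not controlled) | CCOC(O[Si](C)(C)C)=C(C)C(O[Si](C)(C)C)=CCC=C(C)C | intermediate
8 | (S)-3-(4-hydroxyphenyl)lactic acid, (2S)-2-hydroxy-3-(4-hydroxyphenyl)propanoic acid | O[C@@H](Cc1ccc(O)cc1)C(=O)O | starting material
9 | methyl (2S)-2-hydroxy-3-(4-hydroxyphenyl)propanoate | COC(=O)[C@@H](O)Cc1ccc(O)cc1 | intermediate
10 | methyl (2S)-2-(tert-butyldimethylsilyloxy)-3-[4-(tert-butyldimethylsilyloxy)phenyl]propanoate | COC(=O)[C@@H](O[Si](C)(C)C(C)(C)C)Cc1ccc(O[Si](C)(C)C(C)(C)C)cc1 | intermediate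
11 | (2S)-2-(tert-butyldimethylsilyloxy)-3-[4-(tert-butyldimethylsilyloxy)phenyl]-N-methoxy-N-methylpropanamide | CON(C)C(=O)[C@@H](O[Si](C)(C)C(C)(C)C)Cc1ccc(O[Si](C)(C)C(C)(C)C)cc1 | intermediate
12 | ethynylmagnesium bromide | C#C[Mg]Br | starting material
13 | bromomagnesium alkoxide of the tetrahedral N-methoxy-N-methyl hemiaminal (acetylide adduct of 11, S at the silyloxy carbon, new carbon not defined) | C#CC(O[Mg]Br)(N(C)OC)[C@@H](O[Si](C)(C)C(C)(C)C)Cc1ccc(O[Si](C)(C)C(C)(C)C)cc1 | intermediate
14 | (4S)-4-(tert-butyldimethylsilyloxy)-5-[4-(tert-butyldimethylsilyloxy)phenyl]pent-1-yn-3-one | C#CC(=O)[C@@H](O[Si](C)(C)C(C)(C)C)Cc1ccc(O[Si](C)(C)C(C)(C)C)cc1 | intermediate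
15 | (2S)-2-(tert-butyldimethylsilyloxy)-3-[4-(tert-butyldimethylsilyloxy)phenyl]-1-[6-ethoxy-5-methyl-3-(3-methylbut-2-en-1-yl)-4,6-bis(trimethylsilyloxy)cyclohexa-1,4-dien-1-yl]propan-1-one (ring sp3 centres not defined) | CCOC1(O[Si](C)(C)C)C(C)=C(O[Si](C)(C)C)C(CC=C(C)C)C=C1C(=O)[C@@H](O[Si](C)(C)C(C)(C)C)Cc1ccc(O[Si](C)(C)C(C)(C)C)cc1 | intermediate
16 | (2S)-2-(tert-butyldimethylsilyloxy)-3-[4-(tert-butyldimethylsilyloxy)phenyl]-1-[2,4-dihydroxy-3-methyl-5-(3-methylbut-2-en-1-yl)phenyl]propan-1-one | CC(C)=CCc1cc(C(=O)[C@@H](O[Si](C)(C)C(C)(C)C)Cc2ccc(O[Si](C)(C)C(C)(C)C)cc2)c(O)c(C)c1O | intermediate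
17 | Lespeflorin C5, (2S)-1-[2,4-dihydroxy-3-methyl-5-(3-methylbut-2-en-1-yl)phenyl]-2-hydroxy-3-(4-hydroxyphenyl)propan-1-one | CC(C)=CCc1cc(C(=O)[C@@H](O)Cc2ccc(O)cc2)c(O)c(C)c1O | target

**Step count**
Total steps: 9. Longest linear sequence: 6 steps (8 to 17 through steps 4, 5, 6, 7, 8 and 9); the diene arm is 3 steps (1 to 7).

**Steps most likely to fail**

Step 8. Ring closure at the hindered, fully substituted ketene-acetal terminus may lag behind the first carbon–carbon bond formation, so that the reaction stalls at open-chain Michael adducts, or protodesilylation of the diene may outrun the cycloaddition. The fallback forms the aryl–acyl bond on a preformed ring instead of building ring A; it sets out from Weinreb amide 11 and comes back at 16.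
- Commercial 2-methylresorcinol would be dibrominated (Br2, 2 equiv, AcOH/CH2Cl2, 0 °C) at its only two activated positions to 4,6-dibromo-2-methylbenzene-1,3-diol F1.
- Allylation (allyl bromide, K2CO3, DMF) would give 1,3-bis(allyloxy)-4,6-dibromo-2-methylbenzene F2.
- A single bromine–lithium exchange (n-BuLi, 1.0 equiv, THF, −78 °C), transmetalation with CuBr·SMe2 and coupling with prenyl bromide 2 would give 1,3-bis(allyloxy)-4-bromo-2-methyl-6-(3-methylbut-2-en-1-yl)benzene F3.
- A second bromine–lithium exchange at −78 °C, kept cold to forestall anionic cyclisation onto the allyl ethers, and trapping with 11 would give (2S)-1-[2,4-bis(allyloxy)-3-methyl-5-(3-methylbut-2-en-1-yl)phenyl]-2-(tert-butyldimethylsilyloxy)-3-[4-(tert-butyldimethylsilyloxy)phenyl]propan-1-one F4.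
- Deallylation with catalytic Pd(PPh3)4 (a zerovalent palladium complex) and morpholine in THF at rt, which leaves the prenyl group and both TBS ethers alone, would free the two ring phenols and return 16.

Step 3. Incomplete gamma-deprotonation or C-silylation by the lithium amide route, and hydrolysis of the moisture-sensitive diene during handling, may erode the quality of 7. The fallback sets out from keto ester 4 and comes back at diene 7: one-pot soft enolisation with trimethylsilyl triflate (2.2 equiv) and Et3N (2.5 equiv) in Et2O at 0 °C, followed by separation of the triethylammonium triflate layer, silylates both carbonyl oxygens without any strong base. It bypasses 5 and 6 and passes through no compound outside the compound list (entry F0).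

Step 7. Conjugate addition of the liberated amine to the ynone, a second acetylide addition, or oligomerisation of the terminal ynone during quench and isolation may consume 14. The fallback changes the oxidation-state sequence so that no amine is released beside the ynone; it sets out from 11 and comes back at 14.
- Reduction with i-Bu2AlH (THF, −78 °C) would give (2S)-2-(tert-butyldimethylsilyloxy)-3-[4-(tert-butyldimethylsilyloxy)phenyl]propanal F5, used crude to limit epimerisation.
- Addition of 12 at −78 °C would give (4S)-4-(tert-butyldimethylsilyloxy)-5-[4-(tert-butyldimethylsilyloxy)phenyl]pent-1-yn-3-ol F6, either carbinol epimer being acceptable.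
- Oxidation with Dess–Martin periodinane and NaHCO3 in CH2Cl2 would return 14.

**Further compounds**
F0 | step 3 | none | none
F1 | step 8 | 4,6-dibromo-2-methylbenzene-1,3-diol | Cc1c(O)c(Br)cc(Br)c1O
F2 | step 8 | 1,3-bis(allyloxy)-4,6-dibromo-2-methylbenzene | Cc1c(OCC=C)c(Br)cc(Br)c1OCC=C
F3 | step 8 | 1,3-bis(allyloxy)-4-bromo-2-methyl-6-(3-methylbut-2-en-1-yl)benzene | Cc1c(OCC=C)c(Br)cc(CC=C(C)C)c1OCC=C
F4 | step 8 | (2S)-1-[2,4-bis(allyloxy)-3-methyl-5-(3-methylbut-2-en-1-yl)phenyl]-2-(tert-butyldimethylsilyloxy)-3-[4-(tert-butyldimethylsilyloxy)phenyl]propan-1-one | C=CCOc1c(C)c(OCC=C)c(CC=C(C)C)cc1C(=O)[C@@H](O[Si](C)(C)C(C)(C)C)Cc1ccc(O[Si](C)(C)C(C)(C)C)cc1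
F5 | step 7 | (2S)-2-(tert-butyldimethylsilyloxy)-3-[4-(tert-butyldimethylsilyloxy)phenyl]propanal | O=C[C@@H](O[Si](C)(C)C(C)(C)C)Cc1ccc(O[Si](C)(C)C(C)(C)C)cc1
F6 | step 7 | (4S)-4-(tert-butyldimethylsilyloxy)-5-[4-(tert-butyldimethylsilyloxy)phenyl]pent-1-yn-3-ol (carbinol carbon not defined) | C#CC(O)[C@@H](O[Si](C)(C)C(C)(C)C)Cc1ccc(O[Si](C)(C)C(C)(C)C)cc1
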